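Atom labels: ring O1–O2–C3(ketal)–C4–C5–C6(H, CH2CO2H); side chain on C3 = C1'–C16'; in open-chain intermediates C1 is the carbon that becomes CO2H.
Retrosynthetic cuts, in order: ester O–CH3; the two ketal bonds O2–C3 and C3–OMe (dioxane back to an open-chain C6-hydroperoxy C3-ketone, stored as its acetone peroxyketal); C6–O1 (enal + hydroperoxide); the enal C=C at C6 (Wittig); C3–C4 (Weinreb amide + acetal Grignard); C5'–C6' (Sonogashira); C6'=C7' (Takai).
Forward: two short branches give the vinyl iodide and the alkynyl Weinreb amide; they are coupled, the chain is extended to the keto enal, the peroxide is added, C1 is oxidised and esterified, and the only ring, the 1,2-dioxane, closes in step 12, one step before the end.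
Enabling feature: C3 is a ketone at the ketal oxidation level lying four atoms (C3–C4–C5–C6) from the peroxide-bearing C6, so an OOH group on C6 reaches the C3 carbonyl through a six-membered ring and methanol completes the ketal.
Stereochemistry: C6 (S) from face-selective, amine-catalysed peroxide addition to the enal; C3 (R) from thermodynamic (anomeric) control in the ring closure, relative to C6; the 6'E alkene from the Takai olefination, kept through the Sonogashira coupling.

Key step: step 12

Assumption: in step 9 the hydroperoxide is taken to attack the s-trans (E)-iminium ion on the face remote from the diphenyl(silyloxy)methyl group, which for the (R)-amine leads to 3S; if the sense proved opposite, the (S)-amine would be used and nothing else changes.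

Step 1
Reactants: 1 dec-9-en-1-ol
Product: 2 dec-9-enal
Conditions: TEMPO (10 mol %), PhI(OAc)2 (1.1 equiv), CH2Cl2, 20 °C
Reagents that add atoms: none
Why: A TEMPO/oxoammonium oxidation with PhI(OAc)2 as terminal oxidant takes the primary alcohol to the aldehyde without over-oxidation and leaves the terminal alkene alone.

Step 2
Reactants: 2 dec-9-enal
Product: 3 (1E)-1-iodoundeca-1,10-diene
Conditions: CrCl2 (6 equiv), CHI3 (2 equiv), THF/1,4-dioxane (1:6), 0 to 20 °C
Reagents that add atoms: iodoform, IC(I)I
Why: Takai olefination: the gem-dichromium reagent formed from CHI3 and CrCl2 adds to the aldehyde and eliminates to the vinyl iodide, the E geometry being the one this reaction favours for unbranched aldehydes and the dioxane co-solvent raising that preference.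

Step 3
Reactants: 4 hex-5-ynoic acid
Product: 6 N-methoxy-N-methylhex-5-ynamide, via acyl imidazole 5 (not isolated)
Conditions: CDI (1.1 equiv), CH2Cl2, 20 °C; then MeNH(OMe)·HCl (1.2 equiv), 20 °C
Reagents that add atoms: N,O-dimethylhydroxylamine hydrochloride, CNOC.Cl
Why: Weinreb amide formation by acyl transfer: CDI converts the acid into the acyl imidazole, which acylates the hydroxylamine nitrogen, and the terminal alkyne takes no part.

Step 4
Reactants: 3 (1E)-1-iodoundeca-1,10-diene; 6 N-methoxy-N-methylhex-5-ynamide
Product: 7 (7E)-N-methoxy-N-methylheptadeca-7,16-dien-5-ynamide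
Conditions: PdCl2(PPh3)2 (3 mol %), CuI (6 mol %), Et3N, THF, 20 °C
Reagents that add atoms: none
Why: Sonogashira coupling joins the terminal alkyne to the vinyl iodide with retention of the E geometry, the Weinreb amide and the terminal alkene being inert to the Pd/Cu cycle.

Step 5
Reactants: 7 (7E)-N-methoxy-N-methylheptadeca-7,16-dien-5-ynamide; 8 2-(2-bromoethyl)-1,3-dioxolane
Product: 10 (9E)-1-(1,3-dioxolan-2-yl)nonadeca-9,18-dien-7-yn-3-one, via Grignard reagent 9 (not isolated)
Conditions: 8, Mg, THF, 25 °C; then 7, THF, 0 °C; then H2O
Reagents that add atoms: none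
Why: Weinreb ketone synthesis: the Grignard reagent adds once, the magnesium chelate of the tetrahedral adduct holds until the aqueous quench so that no tertiary alcohol forms, and with the alkyne now internal no acidic C–H consumes the reagent.

Step 6
Reactants: 10 (9E)-1-(1,3-dioxolan-2-yl)nonadeca-9,18-dien-7-yn-3-one
Product: 11 (10E)-4-oxoicosa-10,19-dien-8-ynal
Conditions: 2 M aq. HCl/THF (1:4), 20 °C
Reagents that add atoms: water, O
Why: Acid-catalysed acetal hydrolysis releases the aldehyde, while the isolated ketone, the enyne and the terminal alkene are stable to dilute aqueous acid at room temperature.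

Step 7
Reactants: 11 (10E)-4-oxoicosa-10,19-dien-8-ynal; 12 (triphenylphosphoranylidene)acetaldehyde
Product: 13 (2E,12E)-6-oxodocosa-2,12,21-trien-10-ynal
Conditions: toluene, 80 °C
Reagents that add atoms: none
Why: Wittig olefination with the formyl-stabilised ylide takes place only at the aldehyde, the ketone being too unreactive towards a stabilised ylide, and gives the (E)-enal as stabilised ylides do.

Step 8
Reactants: 14 2,3-dimethylbut-2-ene
Product: 15 2-methoxypropan-2-yl hydroperoxide
Conditions: O3, MeOH/CH2Cl2 (1:4), −78 °C; N2 purge; kept and used as a solution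
Reagents that add atoms: ozone, [O-][O+]=O; methanol, CO
Why: Criegee ozonolysis in a participating solvent: the primary ozonide of the symmetrical alkene splits into acetone and the acetone carbonyl oxide, which methanol traps as the α-methoxy hydroperoxide.

Step 9
Reactants: 13 (2E,12E)-6-oxodocosa-2,12,21-trien-10-ynal; 15 2-methoxypropan-2-yl hydroperoxide
Product: 16 (3S,12E)-3-[(2-methoxypropan-2-yl)peroxy]-6-oxodocosa-12,21-dien-10-ynal
Conditions: (R)-2-[diphenyl(trimethylsilyloxy)methyl]pyrrolidine (20 mol %), PhCO2H (20 mol %), 15 (2 equiv), toluene, 0 °C; taken on crude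
Reagents that add atoms: none
Why: Iminium-catalysed enantioselective oxa-Michael addition (β-peroxidation of an enal): the hydroperoxide attacks C3 of the s-trans (E)-iminium ion on the face remote from the diphenyl(trimethylsilyloxy)methyl group, which with the (R)-amine sets 3S, while benzoic acid protonates the resulting enamine before it can close onto the O–O bond and the hindered secondary amine does not condense with the saturated C6 ketone.

Step 10
Reactants: 16 (3S,12E)-3-[(2-methoxypropan-2-yl)peroxy]-6-oxodocosa-12,21-dien-10-ynal
Product: 17 (3S,12E)-3-[(2-methoxypropan-2-yl)peroxy]-6-oxodocosa-12,21-dien-10-ynoic acid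
Conditions: NaClO2, NaH2PO4, 2-methylbut-2-ene, t-BuOH/H2O, 0 °C
Reagents that add atoms: sodium chlorite NaClO2, [Na+].[O-]Cl=O
Why: Pinnick oxidation: chlorous acid adds to the aldehyde and fragments to the carboxylic acid under buffered, mildly acidic conditions in which the C3 centre cannot be lost by retro-addition, and 2-methylbut-2-ene removes the hypochlorous acid that would otherwise attack the alkenes.

Step 11
Reactants: 17 (3S,12E)-3-[(2-methoxypropan-2-yl)peroxy]-6-oxodocosa-12,21-dien-10-ynoic acid
Product: 18 methyl (3S,12E)-3-[(2-methoxypropan-2-yl)peroxy]-6-oxodocosa-12,21-dien-10-ynoate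
Conditions: TMSCHN2, MeOH/toluene (1:4), 0 °C
Reagents that add atoms: (trimethylsilyl)diazomethane, C[Si](C)(C)C=[N+]=[N-]
Why: Diazoalkane esterification of the carboxylic acid is fast at 0 °C and needs neither acid nor base, so the acid-labile peroxyketal and the base-labile β-peroxy carbonyl unit are both preserved.

Step 12
Reactants: 18 methyl (3S,12E)-3-[(2-methoxypropan-2-yl)peroxy]-6-oxodocosa-12,21-dien-10-ynoate
Product: 21 methyl 2-[(3R,6S)-3-[(6E)-hexadeca-6,15-dien-4-yn-1-yl]-3-methoxy-1,2-dioxan-6-yl]acetate, via hydroperoxy ketone 19 (not isolated), via peroxyhemiketal 20 (not isolated)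
Conditions: TsOH·H2O (10 mol %), MeOH, 0 to 20 °C; NaHCO3 quench
Reagents that add atoms: methanol, CO
Why: Acid-catalysed exchange with methanol strips the 2-methoxypropan-2-yl group from 18 and frees the C6 hydroperoxide 19, whose terminal oxygen adds to the protonated C3 ketone to give the cyclic peroxyhemiketal 20; loss of water from 20 gives a ring peroxycarbenium ion that methanol captures, so that O2–C3 and C3–OMe are both made in this flask. The closest known reaction type is the acid-catalysed peroxyketalization of γ-hydroperoxy ketones, through 3-hydroxy-1,2-dioxanes, to 3-alkoxy-1,2-dioxanes. The single ring, the 1,2-dioxane, closes in the 6-exo-trig mode by attack of O2 on the C3 carbonyl. The new stereocentre C3 is set under thermodynamic control, every step being reversible: the anomeric effect holds the methoxy group axial while the C3 chain and the C6 CH2CO2Me arm lie equatorial, which is 3R relative to the fixed 6S centre. The step needs ring closure to win over open-chain ketal formation and the peroxide to survive: the saturated C4–C5 tether makes the six-membered closure entropically favoured, the acidic medium excludes base-triggered loss of the β-peroxy group, the methyl ester cannot be changed by methanol, and the enyne and alkenes are inert to catalytic TsOH.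

Step 13
Reactants: 21 methyl 2-[(3R,6S)-3-[(6E)-hexadeca-6,15-dien-4-yn-1-yl]-3-methoxy-1,2-dioxan-6-yl]acetate
Product: 22 2-[(3R,6S)-3-[(6E)-hexadeca-6,15-dien-4-yn-1-yl]-3-methoxy-1,2-dioxan-6-yl]acetic acid
Conditions: LiOH·H2O (3 equiv), THF/H2O (3:1), 0 °C; then 0.5 M aq. HCl to pH 4, 0 °C
Reagents that add atoms: lithium hydroxide LiOH, [Li+].[OH-]
Why: Saponification (hydroxide addition–elimination at the ester carbonyl) at 0 °C is faster than deprotonation α to the ester, so the acid should be released without retro-oxa-Michael loss of the peroxide, and cold acidification to pH 4 leaves the methoxy peroxyketal and both stereocentres untouched.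

Compound list
1 | dec-9-en-1-ol | C=CCCCCCCCCO | starting material
2 | dec-9-enal | C=CCCCCCCCC=O | intermediate
3 | (1E)-1-iodoundeca-1,10-diene | C=CCCCCCCC/C=C/I | intermediate
4 | hex-5-ynoic acid | C#CCCCC(=O)O | starting material
5 | 1-(1H-imidazol-1-yl)hex-5-yn-1-one (acyl imidazole) | C#CCCCC(=O)n1ccnc1 | intermediate
6 | N-methoxy-N-methylhex-5-ynamide | C#CCCCC(=O)N(C)OC | intermediate
7 | (7E)-N-methoxy-N-methylheptadeca-7,16-dien-5-ynamide | C=CCCCCCCC/C=C/C#CCCCC(=O)N(C)OC | intermediate
8 | 2-(2-bromoethyl)-1,3-dioxolane | BrCCC1OCCO1 | starting material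
9 | [2-(1,3-dioxolan-2-yl)ethyl]magnesium bromide (Grignard reagent) | Br[Mg]CCC1OCCO1 | intermediate
10 | (9E)-1-(1,3-dioxolan-2-yl)nonadeca-9,18-dien-7-yn-3-one | C=CCCCCCCC/C=C/C#CCCCC(=O)CCC1OCCO1 | intermediate
11 | (10E)-4-oxoicosa-10,19-dien-8-ynal | C=CCCCCCCC/C=C/C#CCCCC(=O)CCC=O | intermediate
12 | (triphenylphosphoranylidene)acetaldehyde | O=CC=P(c1ccccc1)(c1ccccc1)c1ccccc1 | starting material
13 | (2E,12E)-6-oxodocosa-2,12,21-trien-10-ynal | C=CCCCCCCC/C=C/C#CCCCC(=O)CC/C=C/C=O | intermediate
14 | 2,3-dimethylbut-2-ene | CC(C)=C(C)C | starting material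
15 | 2-methoxypropan-2-yl hydroperoxide | COC(C)(C)OO | intermediate
16 | (3S,12E)-3-[(2-methoxypropan-2-yl)peroxy]-6-oxodocosa-12,21-dien-10-ynal | C=CCCCCCCC/C=C/C#CCCCC(=O)CC[C@@H](CC=O)OOC(C)(C)OC | intermediate
17 | (3S,12E)-3-[(2-methoxypropan-2-yl)peroxy]-6-oxodocosa-12,21-dien-10-ynoic acid | C=CCCCCCCC/C=C/C#CCCCC(=O)CC[C@@H](CC(=O)O)OOC(C)(C)OC | intermediate
18 | methyl (3S,12E)-3-[(2-methoxypropan-2-yl)peroxy]-6-oxodocosa-12,21-dien-10-ynoate | C=CCCCCCCC/C=C/C#CCCCC(=O)CC[C@@H](CC(=O)OC)OOC(C)(C)OC | intermediate
19 | methyl (3S,12E)-3-hydroperoxy-6-oxodocosa-12,21-dien-10-ynoate (hydroperoxy ketone) | C=CCCCCCCC/C=C/C#CCCCC(=O)CC[C@@H](CC(=O)OC)OO | intermediate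
20 | methyl 2-[(6S)-3-[(6E)-hexadeca-6,15-dien-4-yn-1-yl]-3-hydroxy-1,2-dioxan-6-yl]acetate (peroxyhemiketal, both C3 epimers) | C=CCCCCCCC/C=C/C#CCCCC1(O)CC[C@@H](CC(=O)OC)OO1 | intermediate
21 | methyl 2-[(3R,6S)-3-[(6E)-hexadeca-6,15-dien-4-yn-1-yl]-3-methoxy-1,2-dioxan-6-yl]acetate | C=CCCCCCCC/C=C/C#CCCC[C@]1(OC)CC[C@@H](CC(=O)OC)OO1 | intermediate
22 | 2-[(3R,6S)-3-[(6E)-hexadeca-6,15-dien-4-yn-1-yl]-3-methoxy-1,2-dioxan-6-yl]acetic acid | C=CCCCCCCC/C=C/C#CCCC[C@]1(OC)CC[C@@H](CC(=O)O)OO1 | target

Total step count: 13 (including the preparation of hydroperoxide 15).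
Longest linear sequence: 11 steps (steps 1, 2, 4, 5, 6, 7, 9, 10, 11, 12, 13, from dec-9-en-1-ol).

Steps most likely to fail

Step 9. Face differentiation in the attack of the hydroperoxide on the iminium ion may be incomplete, or reversible addition may erode it, leaving the C6 centre of the target enantiomerically impure. The fallback replaces asymmetric induction by classical resolution, but it corrects only this loss of enantiopurity. Closure of the enamine onto the O–O bond or onto the C6 ketone would not be repaired by it. It sets out from acid 17 as obtained from steps 9 and 10. The acid is crystallised as its salt with 1-phenylethylamine (the enantiomer that delivers the 3S acid in the crystals), 1-phenylethylammonium (3S,12E)-3-[(2-methoxypropan-2-yl)peroxy]-6-oxodocosa-12,21-dien-10-ynoate F1, until the salt is diastereomerically uniform. Partition of the salt between ether and cold aqueous NaH2PO4 then returns acid 17, where the route is rejoined before step 11. The mildly basic salt medium is safe for the acid-labile peroxyketal.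

Step 12. The exchange may stall at the peroxyhemiketal, or equilibration at C3 may be slow enough that long exposure to acid degrades the peroxide. The fallback splits the step and forms the C3–OMe bond under aprotic, irreversible conditions. It sets out from 18: aqueous acetic acid in THF frees hydroperoxide 19, which closes to peroxyhemiketal 20 (O2–C3 formed as before), and 20 is now isolated. It is then ketalised with methoxytrimethylsilane and catalytic TMSOTf in CH2Cl2 at −78 °C (silyl-triflate-catalysed ketalization). The ring peroxycarbenium ion should be captured axially to give 21, where the route is rejoined. This detour makes no compound outside the list (none F0).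

Step 13. Hydroxide may deprotonate α to the ester and expel the peroxide (retro-oxa-Michael), or remove the C6 hydrogen with O–O cleavage. The fallback carries C1 at the alcohol oxidation level through the ring closure and oxidises last, so that no base meets the β-peroxy carbonyl unit. It sets out from aldehyde 16: NaBH4 in EtOH/CH2Cl2 at −78 °C, selective for the aldehyde over the ketone, gives (3S,12E)-1-hydroxy-3-[(2-methoxypropan-2-yl)peroxy]docosa-12,21-dien-10-yn-6-one F2. The acidic-methanol peroxyketalization of step 12 (TsOH·H2O, MeOH) then gives 2-[(3R,6S)-3-[(6E)-hexadeca-6,15-dien-4-yn-1-yl]-3-methoxy-1,2-dioxan-6-yl]ethan-1-ol F3, the large excess of methanol outcompeting the pendant hydroxyl for the peroxycarbenium ion. Oxidation of the primary alcohol with TEMPO (cat.) and PhI(OAc)2 in MeCN/H2O then gives the acid, rejoining the route at target 22.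

Further compounds
F1 | step 9 | 1-phenylethylammonium (3S,12E)-3-[(2-methoxypropan-2-yl)peroxy]-6-oxodocosa-12,21-dien-10-ynoate (hand of the amine not drawn) | C=CCCCCCCC/C=C/C#CCCCC(=O)CC[C@@H](CC(=O)[O-])OOC(C)(C)OC.CC([NH3+])c1ccccc1
F0 | step 12 | none | none
F2 | step 13 | (3S,12E)-1-hydroxy-3-[(2-methoxypropan-2-yl)peroxy]docosa-12,21-dien-10-yn-6-one | C=CCCCCCCC/C=C/C#CCCCC(=O)CC[C@@H](CCO)OOC(C)(C)OC
F3 | step 13 | 2-[(3R,6S)-3-[(6E)-hexadeca-6,15-dien-4-yn-1-yl]-3-methoxy-1,2-dioxan-6-yl]ethan-1-ol | C=CCCCCCCC/C=C/C#CCCC[C@]1(OC)CC[C@@H](CCO)OO1
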